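(The earlier runs and the new flask were generated by integration for substances that don't exist; noise was put on by code.)

How far does the electrophile get in grey, blue and violet, and does more nucleophile carry it further? I want an answer from a count, with no rate constant, and a ladder of times gives me one.

| setting | beta | grey | blue | violet |
|---|---|---|---|---|
| electrophile | 0.20 M | 0.20 M | 0.20 M | 0.20 M |
| nucleophile | 0.19 M (fed, over 1.0 h) | 0.190 M (fed, over 1.0 h) | 0.250 M (fed, over 1.0 h) | 0.320 M (fed, over 1.0 h) |
| protic impurity | 0.040 M | 0.0600 M | 0.0600 M | 0.0600 M |
| remark | run made earlier |  |  |  |
| time |  | 2.0 h | 2.0 h | 2.0 h |

- beta (time / min: electrophile / %, target / %): 4.00: 82, 3; 10.0: 72, 4; 20.0: 68, 13; 30.0: 56, 24; 40.0: 49, 31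

(standard deviation of a reading: 1.5 percentage points)

- the numbers in the tables scatter with a standard deviation of 1.5 percentage points
- no earlier run changes the charge of protic impurity; that part of a forecast is a guess

* part of the electrophile that has reacted at the end, grey
* part of the electrophile that has reacted at the end, blue
* part of the electrophile that has reacted at the end, violet
* what raising the concentration of nucleophile from its lowest to its highest value here does to the part of the electrophile that has reacted (changes below 5 percentage points count as none) (it falls / it rises / no change)

The first rung is the protic impurity. In beta the electrophile is down by 18.0 % at 4.00 min, with 3 % of target, and that time is shorter than the feed. At 40.0 min electrophile and target together fall short of the charge by 20.0 %, close to the impurity's share of the charge, 20.0 %. So I take the impurity as removing electrophile one for one, and at the new charge that is a guess.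

The middle rung is the feed. By 40.0 min beta has received 0.127 M of nucleophile but holds 0.0620 M of target. I call nucleophile fed per target formed the price of target, 2.04. The symmetric case, one nucleophile per target, is the zero of my scale, and this reading stands at twice that, with the scatter of a reading.

The last rung is the second hour. Beta stops before it, so I assume the price holds and the feed's end ends the gain:

[electrophile] − [protic impurity] = 0.140 M

balance charge = price × 0.140 M = 0.286 M

reacted = ([protic impurity] + charge/price) / [electrophile], capped at the whole charge of electrophile

grey 76.5 %, blue 91.2 %, violet 100 %

By this count nucleophile is the limiting reagent in blue, whose charge is below the balance, and in grey, whose charge is below it too, while violet lies above it. I expect a rise of 23 percentage points.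

The forecast gives 93 %, 98 % and 99.5 %, higher than my grey and blue, on the ground that “nucleophile accumulates”, and its trend reads: it rises.

    electrophile + nucleophile → acid set free + target (k = 4.60 L mol⁻¹ min⁻¹)
    nucleophile + acid set free ⇌ protonated nucleophile, settled at all times (K = 48000 L mol⁻¹)
    electrophile + acid set free ⇌ idle adduct, settled at all times (K = 13.0 L mol⁻¹)
    electrophile + protic impurity → quenched substrate (k = 3.40 L mol⁻¹ min⁻¹)
    acid set free + target → side product (k = 0.530 L mol⁻¹ min⁻¹)

The flasks give 81.8 %, 94.5 % and >99.9 %, and the trend is: it rises, by 18 points. My grey figure is lower by 5.3 points. In blue at 2.00 h, 0.122 M of target stands beside 0.120 M of protonated nucleophile. A neighbour of blue with 0.062 M of nucleophile is priced at 15.2 % of target, and that flask holds 16.9 %.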